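The plan rests on a retro-[4+2] cut of the bicyclo[2.2.2]octane (C1 = C–OH bridgehead, C4 = CH bridgehead). The CMe2–CH bridge (C3–C2) is laid across C4 and C1 of a 1-silyloxycyclohexa-1,3-diene in one operation. The step exploits two features. The first is the bridgehead carbinol C1 next to the benzyl-bearing C2, which is the "ortho" pattern of a 1-oxygenated diene and an aryl enone. The second is the quaternary C8, whose side chain is carried as a rod-like propynyl group so that the dienophile enters on that face. The precursors are dienol silyl ether 27 and 1-aryl-3-methylbut-2-en-1-one 18. Alkyne zipper, acetylide opening of the oxepane-half spiro-epoxide 12, hydrogenation and sulfation finish the route.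

Key step: step 16

Numbering used:
- Bicyclooctane: C1 oxygenated bridgehead, C2 CH carrying the benzylic carbon, C3 CMe2, C4 CH bridgehead, C5–C6 two-carbon bridge, C7 CH2, C8 quaternary carbon.
- Benzoxepine: O1, C2 (CMe2), C5a (angular C–CH3), C6 (ketone or carbinol carbon), C7 (CH–CH3), C9a (O–CH).

Assumption: the target is drawn as the free hydrogen sulfate, so sulfates are written in the acid form. The last step ends with a short cation exchange, and the compound would be stored as a salt.

**Oxepane half (steps 1–8)**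

Step 1
Reactants: 1 2-methylcyclohexane-1,3-dione; 2 acrolein
Product: 3 3-(1-methyl-2,6-dioxocyclohexyl)propanal
Conditions: Et3N (cat.), H2O, rt
Reagents that add atoms: none
Why: Michael addition of the acidic 1,3-dione to acrolein should give clean C-alkylation and create the still prochiral quaternary carbon.

Step 2
Reactants: 3 3-(1-methyl-2,6-dioxocyclohexyl)propanal
Product: 4 2-methyl-2-(4-methylpent-3-en-1-yl)cyclohexane-1,3-dione
Conditions: i-PrPPh3I, n-BuLi, THF, 0 °C; then 3, −78 °C → rt
Reagents that add atoms: isopropyltriphenylphosphonium iodide, CC(C)[P+](c1ccccc1)(c1ccccc1)c1ccccc1.[I-]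
Why: Wittig olefination, in which the aldehyde should react far faster than the two ketones flanking the quaternary carbon.

Step 3
Reactants: 4 2-methyl-2-(4-methylpent-3-en-1-yl)cyclohexane-1,3-dione
Product: 5 (2R,3R)-3-hydroxy-2-methyl-2-(4-methylpent-3-en-1-yl)cyclohexan-1-one (OH cis to the chain)
Conditions: (S)-Me-CBS (20 mol %), catecholborane (1 equiv), toluene, −78 → −40 °C; aq. NaOH work-up
Reagents that add atoms: none
Why: Corey–Bakshi–Shibata reduction used as a desymmetrisation, in which the catalyst (quaternary carbon as the large group) should fix the (R)-carbinol and hydride enters anti to the axial chain, so one reduction sets C3 and the quaternary C2 while catecholborane spares the alkene.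

Step 4
Reactants: 5 (2R,3R)-3-hydroxy-2-methyl-2-(4-methylpent-3-en-1-yl)cyclohexan-1-one
Product: 7 (2R,3S)-3-hydroxy-2-methyl-2-(4-methylpent-3-en-1-yl)cyclohexan-1-one (OH trans to the chain), via 4-nitrobenzoate ester 6 (not isolated)
Conditions: 4-O2NC6H4CO2H, PPh3, DIAD, toluene, 0 °C → rt; then K2CO3 (cat.), MeOH, 0 °C
Reagents that add atoms: 4-nitrobenzoic acid, O=C(O)c1ccc(cc1)[N+](=O)[O-]
Why: Mitsunobu inversion followed by mild methanolysis turns the carbinol into the epimer trans to the chain that a trans-fused ring needs, and elimination toward the quaternary carbon is impossible.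

Step 5
Reactants: 7 (2R,3S)-3-hydroxy-2-methyl-2-(4-methylpent-3-en-1-yl)cyclohexan-1-one
Product: 8 (5aR,9aS)-2,2,5a-trimethyloctahydro-1-benzoxepin-6(2H)-one (trans-fused)
Conditions: Co(salen) catalyst (5 mol %), N-fluoro-2,4,6-trimethylpyridinium triflate, (Me2SiH)2O, PhCF3, rt
Reagents that add atoms: none
Why: Cobalt-catalysed MHAT/radical–polar crossover hydroalkoxylation (a type known to close medium rings), in which H adds to the CH end of the alkene and the tertiary cation equivalent is captured Markovnikov by the hydroxyl group without touching the ketone or any stereocentre.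

Step 6
Reactants: 8 (5aR,9aS)-2,2,5a-trimethyloctahydro-1-benzoxepin-6(2H)-one
Product: 10 (5aR,7S,9aS)-2,2,5a,7-tetramethyloctahydro-1-benzoxepin-6(2H)-one, via lithium enolate 9 (not isolated)
Conditions: LDA, THF, −78 °C; MeI, −78 → 0 °C; then NaOMe (cat.), MeOH, rt
Reagents that add atoms: iodomethane, CI
Why: Enolate alkylation at the only enolisable position, then base equilibration, which should place the C7 methyl group equatorial because the axial epimer is syn-diaxial to the angular C5a methyl group.

Step 7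
Reactants: 10 (5aR,7S,9aS)-2,2,5a,7-tetramethyloctahydro-1-benzoxepin-6(2H)-one
Product: 11 (5aS,7S,9aS)-2,2,5a,7-tetramethyl-6-methylidenedecahydro-1-benzoxepine
Conditions: MePPh3Br, KOt-Bu, toluene, 100 °C
Reagents that add atoms: methyltriphenylphosphonium bromide, C[P+](c1ccccc1)(c1ccccc1)c1ccccc1.[Br-]
Why: Wittig methylenation under the forcing conditions used for hindered ketones, where any epimerisation at C7 only returns the favoured equatorial methyl epimer.

Step 8
Reactants: 11 (5aS,7S,9aS)-2,2,5a,7-tetramethyl-6-methylidenedecahydro-1-benzoxepine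
Product: 12 (5aR,6S,7S,9aS)-2,2,5a,7-tetramethyloctahydro-2H-spiro[1-benzoxepine-6,2'-oxirane]
Conditions: mCPBA, NaHCO3, CH2Cl2, 0 °C
Reagents that add atoms: mCPBA, O=C(OO)c1cccc(Cl)c1
Why: Prilezhaev epoxidation, in which the axial C5a methyl group shields one face of the exocyclic alkene so that oxygen arrives axially on the opposite face and sets C6 with O anti to that methyl group (a carbon nucleophile added to ketone 10 would come from this same face and give the wrong epimer).

**Dienophile (steps 9–11)**

Step 9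
Reactants: 13 2',5'-dihydroxyacetophenone; 14 acetone
Product: 15 6-hydroxy-2,2-dimethylchroman-4-one
Conditions: pyrrolidine (cat.), toluene, reflux
Reagents that add atoms: none
Why: Kabbe condensation (enamine aldol condensation followed by oxa-Michael closure) should install the Me2C=CH–C(=O)Ar carbon set in masked form.

Step 10
Reactants: 15 6-hydroxy-2,2-dimethylchroman-4-one
Product: 16 6-(benzyloxy)-2,2-dimethylchroman-4-one
Conditions: BnBr, K2CO3, DMF, rt
Reagents that add atoms: benzyl bromide, BrCc1ccccc1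
Why: Williamson ether synthesis on the only free phenol marks the oxygen that will later carry the sulfate.

Step 11
Reactants: 16 6-(benzyloxy)-2,2-dimethylchroman-4-one
Product: 18 4-(benzyloxy)-2-(3-methylbut-2-enoyl)phenyl ethyl carbonate, via potassium phenoxide 17 (not isolated)
Conditions: KHMDS (1.05 equiv), THF, −78 → 0 °C; then ClCO2Et, 0 °C
Reagents that add atoms: ethyl chloroformate, CCOC(=O)Cl
Why: E1cB retro-oxa-Michael opening of the chromanone enolate to the more stable phenoxide, whose O-acylation should lock the open enone and make it more electrophilic.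

**Bicyclooctane, fragment union and end game (steps 12–23)**

Step 12
Reactants: 19 3-ethoxycyclohex-2-en-1-one; 20 prop-1-yn-1-ylmagnesium bromide
Product: 22 3-(prop-1-yn-1-yl)cyclohex-2-en-1-one, via bromomagnesium alkoxide 21 (not isolated)
Conditions: THF, 0 °C → rt; then 1 M HCl
Reagents that add atoms: water, O
Why: Stork–Danheiser transposition, i.e. 1,2-addition to the vinylogous ester followed by acid hydrolysis, should give the cyclic enynone.

Step 13
Reactants: 22 3-(prop-1-yn-1-yl)cyclohex-2-en-1-one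
Product: 24 (S)-3-methyl-3-(prop-1-yn-1-yl)cyclohexan-1-one, via bromomagnesium enolate 23 (not isolated)
Conditions: MeMgBr, Cu(OTf)2 (5 mol %), chiral hydroxyalkyl-imidazolinium salt (NHC precursor, 7 mol %, the enantiomer that gives the S ketone), Et2O, −10 °C; then 1 M HCl
Reagents that add atoms: methylmagnesium bromide, C[Mg]Br
Why: Copper/NHC-catalysed asymmetric conjugate addition of a Grignard reagent to a cyclic enynone, a reaction type that goes 1,4 rather than 1,6 and builds the quaternary centre (future C8) under ligand control.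

Step 14
Reactants: 24 (S)-3-methyl-3-(prop-1-yn-1-yl)cyclohexan-1-one
Product: 25 (S)-5-methyl-5-(prop-1-yn-1-yl)cyclohex-2-en-1-one
Conditions: IBX, DMSO/toluene, 75 °C
Reagents that add atoms: none
Why: IBX dehydrogenation of a ketone, where the quaternary carbon leaves only one side open to desaturation and rules out aromatisation.

Step 15
Reactants: 25 (S)-5-methyl-5-(prop-1-yn-1-yl)cyclohex-2-en-1-one
Product: 27 (R)-tert-butyldimethyl{[5-methyl-5-(prop-1-yn-1-yl)cyclohexa-1,3-dien-1-yl]oxy}silane, via bromomagnesium dienolate 26 (not isolated)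
Conditions: MeMgBr, FeCl3 (3 mol %), Et2O, −20 °C; then TBSOTf, −78 → 0 °C
Reagents that add atoms: TBSOTf, CC(C)(C)[Si](C)(C)OS(=O)(=O)C(F)(F)F
Why: The Kharasch reagent (MeMgBr with catalytic iron) deprotonates enones at the γ-carbon to the through-conjugated dienolate, whose O-silylation should give the 1-silyloxy diene rather than the cross-conjugated 2-silyloxy isomer formed by amide bases.

Step 16
Reactants: 27 (R)-tert-butyldimethyl{[5-methyl-5-(prop-1-yn-1-yl)cyclohexa-1,3-dien-1-yl]oxy}silane; 18 4-(benzyloxy)-2-(3-methylbut-2-enoyl)phenyl ethyl carbonate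
Product: 28 4-(benzyloxy)-2-{[(1R,2S,4R,8R)-1-(tert-butyldimethylsilyloxy)-3,3,8-trimethyl-8-(prop-1-yn-1-yl)bicyclo[2.2.2]oct-5-en-2-yl]carbonyl}phenyl ethyl carbonate
Conditions: Tf2NH (10 mol %), 27 (1.5 equiv), CH2Cl2, −78 → −40 °C
Reagents that add atoms: none
Why: Silylium-type activation of the enone (TBSNTf2 formed in situ from Tf2NH and 27) should trigger a highly asynchronous normal-demand Diels–Alder reaction in which the remote diene terminus C4 attacks the enone β-carbon (C3) and the enol-silane carbon C2 closes onto the silyloxy-stabilised C1, the silyl group staying on the bridgehead oxygen. The closest known reaction type is the triflimide-catalysed low-temperature Diels–Alder reaction of hindered silyloxydienes with β,β-disubstituted enones, which builds adjacent fully substituted carbons. One new six-membered ring (C1–C2–C3–C4–C5–C6) is closed by [4+2] cycloaddition (in the stepwise limit a 6-(enolexo)-exo-trig Mukaiyama aldol closure), which turns the cyclohexadiene into the bicyclo[2.2.2]octene. The bridgeheads C1 and C4 are set by the diene face, because the C8 stereocentre of 27 lets the gem-dimethyl terminus pass the rod-like propynyl group (far smaller A value than methyl) and keeps it away from the methyl group, while C2 is set by the endo rule with the aroyl group under C5=C6, which is also the less crowded epimer. The needed "ortho" regioselectivity (C1–C2 and C4–C3) follows from the largest HOMO coefficient at C4 of a 1-silyloxydiene and the largest LUMO coefficient at the enone β-carbon. The electron-poor aryl carbonate raises the electrophilicity of 18 and prevents closure to the chromanone.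

Step 17
Reactants: 28 Diels–Alder adduct (aryl ketone carbonate)
Product: 30 4-(benzyloxy)-2-{[(1R,2S,4R,8R)-1-(tert-butyldimethylsilyloxy)-3,3,8-trimethyl-8-(prop-1-yn-1-yl)bicyclo[2.2.2]oct-5-en-2-yl]methyl}phenol, via ortho-quinone methide 29 (not isolated)
Conditions: NaBH4 (excess), THF/H2O, 0 °C → rt
Reagents that add atoms: none
Why: Known reductive deoxygenation of ortho-(alkoxycarbonyloxy)aryl ketones, in which hydride addition, carbonate migration to the benzylic alkoxide, 1,4-elimination to the ortho-quinone methide and a second hydride addition should give ArCH2 and the free ortho phenol without a benzylic cation, while the silyl ether blocks retro-aldol opening.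

Step 18
Reactants: 30 propynyl phenol
Product: 32 4-(benzyloxy)-2-{[(1R,2S,4S,8R)-1-(tert-butyldimethylsilyloxy)-3,3,8-trimethyl-8-(prop-2-yn-1-yl)bicyclo[2.2.2]oct-5-en-2-yl]methyl}phenol, via dipotassium salt 31 (not isolated)
Conditions: KH, H2N(CH2)3NH2 (KAPA, 5 equiv), 0 °C → rt; then H2O
Reagents that add atoms: none
Why: Alkyne zipper reaction driven by formation of the terminal acetylide, in which the quaternary C8 blocks inward migration, the bridged alkene cannot isomerise and no stereocentre is acidic.

Step 19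
Reactants: 32 propargyl phenol
Product: 33 triisopropylsilyl ether of 32 (ortho-OTIPS, configuration unchanged)
Conditions: TIPSOTf, 2,6-lutidine, CH2Cl2, 0 °C
Reagents that add atoms: TIPSOTf, CC(C)[Si](C(C)C)(C(C)C)OS(=O)(=O)C(F)(F)F
Why: Silyl protection of the ortho phenol, so that after debenzylation only the remote phenol is free for sulfation and the group can leave under non-acidic conditions.

Step 20
Reactants: 33 TIPS-protected terminal alkyne; 12 spiro-epoxide
Product: 35 coupled alkynol (C6-OH of the benzoxepine, CH2–C≡C–CH2 tether to C8, all stereocentres as in 12 and 33), via lithium acetylide 34 (not isolated)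
Conditions: n-BuLi, THF, −78 °C; then 12, DMPU, −78 → 60 °C; H2O
Reagents that add atoms: none
Why: SN2 opening of the 2,2-disubstituted epoxide by a lithium acetylide at its CH2 terminus leaves the tertiary C–O bond untouched, so the configuration set in step 8 is kept and the four-carbon tether is complete.

Step 21
Reactants: 35 coupled alkynol
Product: 36 saturated monophenol (butane-1,4-diyl tether, bicyclo[2.2.2]octane, free 4-OH, OTIPS and OTBS kept)
Conditions: H2 (4 bar), 10% Pd/C, EtOAc/EtOH, rt
Reagents that add atoms: none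
Why: Catalytic hydrogenation and hydrogenolysis in one operation should saturate the alkyne and the strained C5=C6 bond and cleave the benzyl ether, with no stereocentre created.

Step 22
Reactants: 36 saturated monophenol
Product: 37 aryl hydrogen sulfate of 36 (handled as its pyridinium salt)
Conditions: SO3·pyridine (3 equiv), pyridine, rt
Reagents that add atoms: sulfur trioxide pyridine complex, [O-]S(=O)(=O)[n+]1ccccc1
Why: O-sulfation with SO3·pyridine should take place only at the single free, unhindered phenol, since the tertiary C6 hydroxyl group is too hindered.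

Step 23
Reactants: 37 protected aryl hydrogen sulfate
Product: 38 CNP0255133.1 (target)
Conditions: TBAF (6 equiv), THF, 60 °C; then strongly acidic cation-exchange resin (H+ form), MeOH/H2O, 0 °C
Reagents that add atoms: none
Why: Fluoride desilylation removes the aryl TIPS and the bridgehead TBS groups under basic conditions that aryl sulfate monoesters tolerate, and a brief cation exchange gives the acid form.

**Compound list**

1 | 2-methylcyclohexane-1,3-dione | CC1C(=O)CCCC1=O | starting material
2 | acrolein | C=CC=O | starting material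
3 | 3-(1-methyl-2,6-dioxocyclohexyl)propanal | CC1(CCC=O)C(=O)CCCC1=O | intermediate
4 | 2-methyl-2-(4-methylpent-3-en-1-yl)cyclohexane-1,3-dione | CC1(CCC=C(C)C)C(=O)CCCC1=O | intermediate
5 | (2R,3R)-3-hydroxy-2-methyl-2-(4-methylpent-3-en-1-yl)cyclohexan-1-one | C1CC[C@@H](O)[C@](CCC=C(C)C)(C)C1=O | intermediate
6 | (1S,2R)-2-methyl-2-(4-methylpent-3-en-1-yl)-3-oxocyclohexyl 4-nitrobenzoate | C1CC[C@H](OC(=O)c2ccc(cc2)[N+](=O)[O-])[C@](CCC=C(C)C)(C)C1=O | intermediate
7 | (2R,3S)-3-hydroxy-2-methyl-2-(4-methylpent-3-en-1-yl)cyclohexan-1-one | C1CC[C@H](O)[C@](CCC=C(C)C)(C)C1=O | intermediate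
8 | (5aR,9aS)-2,2,5a-trimethyloctahydro-1-benzoxepin-6(2H)-one | C1CC[C@@H]2OC(C)(C)CCC[C@@]2(C)C1=O | intermediate
9 | lithium enolate of 8 | [Li]OC1=CCC[C@@H]2OC(C)(C)CCC[C@@]12C | intermediate
10 | (5aR,7S,9aS)-2,2,5a,7-tetramethyloctahydro-1-benzoxepin-6(2H)-one | C[C@H]1CC[C@@H]2OC(C)(C)CCC[C@@]2(C)C1=O | intermediate
11 | (5aS,7S,9aS)-2,2,5a,7-tetramethyl-6-methylidenedecahydro-1-benzoxepine | C[C@H]1CC[C@@H]2OC(C)(C)CCC[C@@]2(C)C1=C | intermediate
12 | (5aR,6S,7S,9aS)-2,2,5a,7-tetramethyloctahydro-2H-spiro[1-benzoxepine-6,2'-oxirane] | C[C@H]1CC[C@@H]2OC(C)(C)CCC[C@@]2(C)[C@]1(O3)C3 | intermediate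
13 | 2',5'-dihydroxyacetophenone | CC(=O)c1cc(O)ccc1O | starting material
14 | acetone | CC(C)=O | starting material
15 | 6-hydroxy-2,2-dimethylchroman-4-one | CC1(C)CC(=O)c2cc(O)ccc2O1 | intermediate
16 | 6-(benzyloxy)-2,2-dimethylchroman-4-one | CC1(C)CC(=O)c2cc(OCc3ccccc3)ccc2O1 | intermediate
17 | potassium 4-(benzyloxy)-2-(3-methylbut-2-enoyl)phenoxide | [K+].[O-]c1ccc(OCc2ccccc2)cc1C(=O)C=C(C)C | intermediate
18 | 4-(benzyloxy)-2-(3-methylbut-2-enoyl)phenyl ethyl carbonate | CC(C)=CC(=O)c1cc(OCc2ccccc2)ccc1OC(=O)OCC | intermediate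
19 | 3-ethoxycyclohex-2-en-1-one | CCOC1=CC(=O)CCC1 | starting material
20 | prop-1-yn-1-ylmagnesium bromide | CC#C[Mg]Br | starting material
21 | bromomagnesium 3-ethoxy-1-(prop-1-yn-1-yl)cyclohex-2-en-1-olate | CCOC1=CC(C#CC)(O[Mg]Br)CCC1 | intermediate
22 | 3-(prop-1-yn-1-yl)cyclohex-2-en-1-one | CC#CC1=CC(=O)CCC1 | intermediate
23 | bromomagnesium enolate of 24 | CC#C[C@]1(C)C=C(O[Mg]Br)CCC1 | intermediate
24 | (S)-3-methyl-3-(prop-1-yn-1-yl)cyclohexan-1-one | CC#C[C@]1(C)CC(=O)CCC1 | intermediate
25 | (S)-5-methyl-5-(prop-1-yn-1-yl)cyclohex-2-en-1-one | CC#C[C@]1(C)CC(=O)C=CC1 | intermediate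
26 | bromomagnesium through-conjugated dienolate of 25 | CC#C[C@]1(C)CC(O[Mg]Br)=CC=C1 | intermediate
27 | (R)-tert-butyldimethyl{[5-methyl-5-(prop-1-yn-1-yl)cyclohexa-1,3-dien-1-yl]oxy}silane | CC#C[C@]1(C)CC(O[Si](C)(C)C(C)(C)C)=CC=C1 | intermediate
28 | (1R,2S,4R,8R) Diels–Alder adduct, aryl ketone carbonate | CC#C[C@]1(C)C[C@@]2(O[Si](C)(C)C(C)(C)C)C=C[C@@H]1C(C)(C)[C@@H]2C(=O)c1cc(OCc2ccccc2)ccc1OC(=O)OCC | intermediate
29 | ortho-quinone methide from 28 | CC#C[C@]1(C)C[C@@]2(O[Si](C)(C)C(C)(C)C)C=C[C@@H]1C(C)(C)[C@@H]2C=C1C=C(OCc2ccccc2)C=CC1=O | intermediate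
30 | (1R,2S,4R,8R) benzyl-type phenol with 8-propynyl group | CC#C[C@]1(C)C[C@@]2(O[Si](C)(C)C(C)(C)C)C=C[C@@H]1C(C)(C)[C@@H]2Cc1cc(OCc2ccccc2)ccc1O | intermediate
31 | dipotassium acetylide phenoxide of 32 | [K+].[K+].[C-]#CC[C@]1(C)C[C@@]2(O[Si](C)(C)C(C)(C)C)C=C[C@@H]1C(C)(C)[C@@H]2Cc1cc(OCc2ccccc2)ccc1[O-] | intermediate
32 | (1R,2S,4S,8R) phenol with 8-(prop-2-yn-1-yl) group | C#CC[C@]1(C)C[C@@]2(O[Si](C)(C)C(C)(C)C)C=C[C@@H]1C(C)(C)[C@@H]2Cc1cc(OCc2ccccc2)ccc1O | intermediate
33 | TIPS ether of 32 | C#CC[C@]1(C)C[C@@]2(O[Si](C)(C)C(C)(C)C)C=C[C@@H]1C(C)(C)[C@@H]2Cc1cc(OCc2ccccc2)ccc1O[Si](C(C)C)(C(C)C)C(C)C | intermediate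
34 | lithium acetylide of 33 | [Li]C#CC[C@]1(C)C[C@@]2(O[Si](C)(C)C(C)(C)C)C=C[C@@H]1C(C)(C)[C@@H]2Cc1cc(OCc2ccccc2)ccc1O[Si](C(C)C)(C(C)C)C(C)C | intermediate
35 | coupled alkynol | C[C@H]1CC[C@@H]2OC(C)(C)CCC[C@@]2(C)[C@]1(O)CC#CC[C@]1(C)C[C@@]2(O[Si](C)(C)C(C)(C)C)C=C[C@@H]1C(C)(C)[C@@H]2Cc1cc(OCc2ccccc2)ccc1O[Si](C(C)C)(C(C)C)C(C)C | intermediate
36 | saturated monophenol | C[C@H]1CC[C@@H]2OC(C)(C)CCC[C@@]2(C)[C@]1(O)CCCC[C@]1(C)C[C@@]2(O[Si](C)(C)C(C)(C)C)CC[C@@H]1C(C)(C)[C@@H]2Cc1cc(O)ccc1O[Si](C(C)C)(C(C)C)C(C)C | intermediate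
37 | protected aryl hydrogen sulfate | C[C@H]1CC[C@@H]2OC(C)(C)CCC[C@@]2(C)[C@]1(O)CCCC[C@]1(C)C[C@@]2(O[Si](C)(C)C(C)(C)C)CC[C@@H]1C(C)(C)[C@@H]2Cc1cc(OS(=O)(=O)O)ccc1O[Si](C(C)C)(C(C)C)C(C)C | intermediate
38 | CNP0255133.1 | C[C@H]1CC[C@@H]2OC(C)(C)CCC[C@@]2(C)[C@]1(O)CCCC[C@]1(C)C[C@@]2(O)CC[C@@H]1C(C)(C)[C@@H]2Cc1cc(OS(=O)(=O)O)ccc1O | target

Total step count: 23.
Longest linear sequence: 12 steps (steps 12–23; steps 1–8 followed by 20–23 are equally long).

**The three steps most likely to fail**

Step 16.
- The bond between C4 (next to the quaternary C8) and the CMe2 carbon may not form.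
- The dienol ether may instead react through its unhindered α-carbon in a simple Mukaiyama–Michael addition, lose its silyl group, or add with poor facial discrimination.
- The fallback sets out from 27 and moves the arene out of the cycloaddition. The smaller and more easily activated 3-methylbut-2-enal is used as dienophile (Me2AlCl or Tf2NH, CH2Cl2, low temperature) to give the endo aldehyde F1.
- Dilithiated 2-bromo-4-(benzyloxy)phenol (n-BuLi, 2 equiv) is added to it to give the ortho-hydroxybenzylic alcohol F2.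
- Acetylation gives the diacetate F3. NaBH4 then cleaves the aryl acetate, expels the benzylic acetate to give the quinone methide 29 and reduces it, which returns the route at 30.

Step 20.
- Attack at the neopentyl-type epoxide CH2 may be slower than base-induced isomerisation of the epoxide to an allylic alcohol.
- The fallback replaces substitution by carbonyl addition and sets out from 11 and 34.
- Dihydroxylation of 11 (OsO4 cat., NMO, same face as the epoxidation) gives the diol F4.
- Selective oxidation of its primary alcohol (TEMPO, PhI(OAc)2) gives the α-hydroxy aldehyde F5.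
- Addition of 34 (2 equiv) gives the propargylic diol F6.
- Reductive transposition with 2-nitrobenzenesulfonylhydrazine, PPh3 and DEAD (Myers allene synthesis, only the secondary alcohol reacts) gives the allene F7.
- Hydrogenation of F7 under the conditions of step 21 returns the route at 36.

Step 5.
- Closure of the seven-membered ring may be slower than reduction or isomerisation of the alkene at the radical or cation stage.
- The fallback sets out from 7 and uses electrophilic metal activation instead of hydrogen-atom transfer.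
- Intramolecular oxymercuration (Hg(O2CCF3)2, MeCN, 0 °C, then aq. NaCl) gives the chloromercurio oxepane F8.
- Radical demercuration of F8 with n-Bu3SnH (which spares the ketone) returns the route at 8.

Further compounds
F1 | step 16 | (1R,2S,4R,8R)-1-(tert-butyldimethylsilyloxy)-3,3,8-trimethyl-8-(prop-1-yn-1-yl)bicyclo[2.2.2]oct-5-ene-2-carbaldehyde | CC#C[C@]1(C)C[C@@]2(O[Si](C)(C)C(C)(C)C)C=C[C@@H]1C(C)(C)[C@@H]2C=O
F2 | step 16 | ortho-hydroxybenzylic alcohol from F1 (carbinol epimers) | CC#C[C@]1(C)C[C@@]2(O[Si](C)(C)C(C)(C)C)C=C[C@@H]1C(C)(C)[C@@H]2C(O)c1cc(OCc2ccccc2)ccc1O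
F3 | step 16 | diacetate of F2 | CC#C[C@]1(C)C[C@@]2(O[Si](C)(C)C(C)(C)C)C=C[C@@H]1C(C)(C)[C@@H]2C(OC(C)=O)c1cc(OCc2ccccc2)ccc1OC(C)=O
F4 | step 20 | 6-(hydroxymethyl)-2,2,5a,7-tetramethyldecahydro-1-benzoxepin-6-ol | C[C@H]1CC[C@@H]2OC(C)(C)CCC[C@@]2(C)[C@]1(O)CO
F5 | step 20 | 6-hydroxy-2,2,5a,7-tetramethyldecahydro-1-benzoxepine-6-carbaldehyde | C[C@H]1CC[C@@H]2OC(C)(C)CCC[C@@]2(C)[C@]1(O)C=O
F6 | step 20 | propargylic diol from F5 and 34 (carbinol epimers) | C[C@H]1CC[C@@H]2OC(C)(C)CCC[C@@]2(C)[C@]1(O)C(O)C#CC[C@]1(C)C[C@@]2(O[Si](C)(C)C(C)(C)C)C=C[C@@H]1C(C)(C)[C@@H]2Cc1cc(OCc2ccccc2)ccc1O[Si](C(C)C)(C(C)C)C(C)C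
F7 | step 20 | allene from F6 | C[C@H]1CC[C@@H]2OC(C)(C)CCC[C@@]2(C)[C@]1(O)C=C=CC[C@]1(C)C[C@@]2(O[Si](C)(C)C(C)(C)C)C=C[C@@H]1C(C)(C)[C@@H]2Cc1cc(OCc2ccccc2)ccc1O[Si](C(C)C)(C(C)C)C(C)C
F8 | step 5 | 3-(chloromercurio) derivative of 8 | C1CC[C@@H]2OC(C)(C)C([Hg]Cl)CC[C@@]2(C)C1=O
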